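Ring B is disconnected at C7–C8 (clerodane numbering), the bond joining the secondary and the tertiary carbinol of the C6–C7–C8 triol. A SmI2 ketyl–carbonyl (pinacol) cyclisation of a C7 aldehyde onto a C8 methyl ketone closes ring B on a finished ring A and sets C7 and C8 at once. It exploits the cis C7/C8 diol of ring B and the trans ring fusion, whose axial Me-19 and Me-20 fix the chair. The precursor is a monocyclic cyclohexene with an α-silyloxy aldehyde arm on C5 and a quaternary C9 (methyl, vinyl, acetyl) on C10, built from (S)-carvone through a δ-lactone template that controls C9; the butenolide is attached last by a Heck reaction.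

Key step: step 9

Remark on numbering: clerodane numbering is used for every compound (ring A = C1–C5 and C10; ring B = C5–C10; Me-17 on C8, Me-18 on C4, Me-19 on C5, Me-20 on C9; side chain C11–C16). "Syn" and "anti" refer to the ring face that carries Me-19.
Assumption: the silyl ketene acetal 2 and 2,2-dimethoxyacetaldehyde 4 (sold as an aqueous solution, dried and distilled before use) are taken as purchasable.

Step 1
Reactants: 1 (S)-carvone; 2 1-methoxy-1-(trimethylsilyloxy)prop-1-ene
Product: 3 methyl 2-[(1R,5S)-2-methyl-5-(prop-1-en-2-yl)-3-(trimethylsilyloxy)cyclohex-2-en-1-yl]propanoate (C9 epimers)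
Conditions: Ph3CSbCl6 (3 mol%), CH2Cl2, −78 °C; pyridine quench
Reagents that add atoms: none
Why: A trityl-cation-catalysed Mukaiyama–Michael addition should deliver the ketene acetal carbon to C10 by axial attack anti to the isopropenyl group and pass the silyl group to the enolate oxygen, so that C10 is set, the C4–C5 enolate is stored regiodefined as its silyl ether, and the configuration at C9 is immaterial because that carbon is re-enolised in step 6.

Step 2
Reactants: 3 silyl enol ether; 4 2,2-dimethoxyacetaldehyde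
Product: 6 (1R,4aR,6S,8aS)-1-(dimethoxymethyl)-4,8a-dimethyl-6-(prop-1-en-2-yl)octahydro-1H-isochromene-3,8-dione (trans-fused keto δ-lactone; C9 epimers), via hydroxy ester 5 (not isolated)
Conditions: KOt-Bu (1.0 equiv), THF, −78 → −30 °C; ZnCl2, −78 °C; 4, −78 °C; aqueous work-up; then PPTS (cat.), PhH, 50 °C
Reagents that add atoms: none
Why: Alkoxide cleavage of the silyl enol ether and transmetalation give the regiodefined tetrasubstituted zinc enolate, whose aldol addition should occur on the ring face anti to the axial C10 side chain (C5 set, Me-19 cis to that chain) through a Zimmerman–Traxler chair in which the acetal-bearing carbon points away from ring A (C6 oxygen set syn to Me-19), and lactonisation onto the methyl ester forestalls retro-aldol cleavage and builds the trans-fused lactone template.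

Step 3
Reactants: 6 keto lactone with isopropenyl group
Product: 7 (1R,4aR,8aS)-1-(dimethoxymethyl)-4,8a-dimethyloctahydro-1H-isochromene-3,8-dione (C9 epimers)
Conditions: O3, MeOH, −78 °C; then FeSO4·7H2O, PhSH, −78 → 23 °C
Reagents that add atoms: none
Why: Ozonolysis of the isopropenyl group in methanol gives an α-methoxy hydroperoxide that divalent iron reduces to an alkoxy radical, β-scission then leaves a secondary ring radical at C2 that is capped by hydrogen transfer from the thiol (hydrodealkenylation), which removes the carvone control element after use and creates no stereocenter.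

Step 4
Reactants: 7 keto lactone
Product: 8 (1R,4aR,8aS)-1-(dimethoxymethyl)-4,8a-dimethyl-3-oxo-3,4,4a,5,6,8a-hexahydro-1H-isochromen-8-yl trifluoromethanesulfonate (C9 epimers)
Conditions: KN(SiMe3)2 (1.05 equiv), THF, −78 °C; PhNTf2, −78 → 0 °C
Reagents that add atoms: N-phenylbis(trifluoromethanesulfonimide), O=S(=O)(N(c1ccccc1)S(=O)(=O)C(F)(F)F)C(F)(F)F
Why: Kinetic deprotonation should occur at C3, the only enolisable position of the ketone and more acidic than the lactone α-position, and O-sulfonylation of the potassium enolate gives the C3=C4 enol triflate (enol triflate formation).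

Step 5
Reactants: 8 enol triflate
Product: 9 (1R,4aR,8aR)-1-(dimethoxymethyl)-4,8,8a-trimethyl-1,4,4a,5,6,8a-hexahydro-3H-isochromen-3-one (C9 epimers)
Conditions: MeZnCl, Pd(PPh3)4 (5 mol%), THF, 50 °C
Reagents that add atoms: methylzinc chloride, C[Zn]Cl
Why: Negishi cross-coupling of the alkenyl triflate with the weakly basic methylzinc reagent should install Me-18 and fix the C3=C4 double bond of ring A while leaving the lactone untouched.

Step 6
Reactants: 9 α-methyl lactone
Product: 10 (1R,4R,4aS,8aR)-1-(dimethoxymethyl)-4-ethenyl-4,8,8a-trimethyl-1,4,4a,5,6,8a-hexahydro-3H-isochromen-3-one (vinyl anti, Me-20 syn to Me-19)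
Conditions: LiN(SiMe3)2, PhMe/THF, −78 → 0 °C; CH2=CHBr (1 M in THF), Pd2(dba)3 (2.5 mol%), P(t-Bu)3 (6 mol%), 23 °C
Reagents that add atoms: vinyl bromide, C=CBr
Why: Palladium-catalysed α-vinylation of the lactone lithium enolate (enolate cross-coupling) should form the quaternary C9, the planar enolate of the trans-fused lactone being attacked on the face anti to the syn-axial Me-19 so that the vinyl group ends anti and Me-20 syn to Me-19, which also erases the C9 epimer mixture.

Step 7
Reactants: 10 vinyl lactone
Product: 11 (3R)-3-[(1S,2R)-2-[(1R)-1-hydroxy-2,2-dimethoxyethyl]-2,3-dimethylcyclohex-3-en-1-yl]-3-methylpent-4-en-2-one (may rest as its cyclic hemiketal)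
Conditions: MeLi (1.3 equiv), THF, −78 °C; then H2O
Reagents that add atoms: methyllithium, [Li]C
Why: Addition of methyllithium to the hindered lactone carbonyl should stop at the tetrahedral lithium lactolate, which on work-up opens to the C8 methyl ketone and frees the C6 hydroxyl (lactone to methyl ketone opening) without touching a stereocenter.

Step 8
Reactants: 11 hydroxy ketone acetal
Product: 14 (2R)-2-[(1R,6S)-1,2-dimethyl-6-[(3R)-3-methyl-2-oxopent-4-en-3-yl]cyclohex-2-en-1-yl]-2-(triethylsilyloxy)acetaldehyde, via silyl ether 12 (not isolated), via collidinium salt 13 (not isolated)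
Conditions: Et3SiOTf (3 equiv), 2,4,6-collidine (4 equiv), CH2Cl2, 0 °C; then H2O, 23 °C
Reagents that add atoms: triethylsilyl trifluoromethanesulfonate, CC[Si](CC)(CC)OS(=O)(=O)C(F)(F)F; water, O
Why: The silyl triflate–collidine pair should first silylate the C6 hydroxyl of the open hydroxy ketone and then ionise the dimethyl acetal to a collidinium adduct that water hydrolyses to the aldehyde under non-acidic conditions (silyl triflate and pyridine-base acetal cleavage), which spares the hindered methyl ketone and the enolisable C6 centre.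

Step 9
Reactants: 14 keto aldehyde
Product: 16 (1R,2S,3R,4R,4aS,8aR)-4-ethenyl-3,4,8,8a-tetramethyl-1,2,3,4,4a,5,6,8a-octahydronaphthalene-1,2,3-triol, via silyl ether diol 15 (not isolated)
Conditions: SmI2 (2.5 equiv), t-BuOH (2 equiv), THF, −78 → −20 °C; aqueous work-up; then PPTS, MeOH, 23 °C on the crude product
Reagents that add atoms: none
Why: SmI2 reduces the C7 aldehyde to a samarium ketyl, which adds to the C8 ketone carbon held on the same metal, and a second electron transfer gives the bridged samarium diolate (intramolecular ketyl–carbonyl pinacol coupling, the closest known type being SmI2 cyclisations of 1,6-keto aldehydes to cis-cyclohexane-1,2-diols). Ring B closes in a 6-exo-trig mode on the C8 carbonyl through a chair transition state trans-fused to ring A. At C7 the ketyl oxygen takes the equatorial site because the axial one is syn-axial to both Me-19 and Me-20, which also places it trans to the equatorial C6 silyloxy group; at C8 the samarium bridge forces the oxygen cis to that on C7, hence axial, leaving Me-17 equatorial. The step needs carbonyl–carbonyl coupling to outrun ketyl addition to the C9 vinyl group, simple reduction and β-elimination of the C6 silyloxy group; chelation of both carbonyls, the six-membered closure and the low temperature secure this. Methanolysis with PPTS then removes the triethylsilyl ether without disturbing the tertiary alcohol.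

Step 10
Reactants: 16 triol
Product: 17 (1R,2S,3R,4R,4aS,8aR)-4-ethenyl-3-hydroxy-3,4,8,8a-tetramethyl-1,2,3,4,4a,5,6,8a-octahydronaphthalene-1,2-diyl diacetate
Conditions: Ac2O, pyridine, DMAP (cat.), CH2Cl2, 23 °C
Reagents that add atoms: acetic anhydride, CC(=O)OC(C)=O
Why: Acylation under nucleophilic catalysis should esterify the two secondary hydroxyls at C6 and C7 and leave the hindered tertiary C8 hydroxyl free (selective acetylation).

Step 11
Reactants: 17 diacetate; 18 4-bromofuran-2(5H)-one
Product: 19 (1R,2S,3R,4R,4aS,8aR)-3-hydroxy-3,4,8,8a-tetramethyl-4-[(E)-2-(5-oxo-2,5-dihydrofuran-3-yl)ethenyl]-1,2,3,4,4a,5,6,8a-octahydronaphthalene-1,2-diyl diacetate (CNP0383656.1)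
Conditions: Pd(OAc)2 (10 mol%), P(o-tol)3 (20 mol%), n-Bu4NCl, NaHCO3, DMF, 70 °C
Reagents that add atoms: none
Why: Mizoroki–Heck coupling should add the butenolide–palladium species to the terminal carbon of the neopentyl vinyl group, and syn β-hydride elimination, possible only toward C12, should give the (E)-C11=C12 diene without touching the hindered ring alkene.

Compound list
1 | (S)-carvone, (5S)-2-methyl-5-(prop-1-en-2-yl)cyclohex-2-en-1-one | CC1=CC[C@@H](CC1=O)C(C)=C | starting material
2 | 1-methoxy-1-(trimethylsilyloxy)prop-1-ene (E/Z mixture) | CC=C(OC)O[Si](C)(C)C | starting material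
3 | methyl 2-[(1R,5S)-2-methyl-5-(prop-1-en-2-yl)-3-(trimethylsilyloxy)cyclohex-2-en-1-yl]propanoate (ester arm trans to isopropenyl; C9 epimers) | CC(C(=O)OC)[C@H]1C[C@H](C(C)=C)CC(O[Si](C)(C)C)=C1C | intermediate
4 | 2,2-dimethoxyacetaldehyde | COC(OC)C=O | starting material
5 | methyl 2-[(1R,2S,5S)-2-[(1R)-1-hydroxy-2,2-dimethoxyethyl]-2-methyl-3-oxo-5-(prop-1-en-2-yl)cyclohexyl]propanoate (aldol adduct; C9 epimers) | COC(OC)[C@H](O)[C@@]1(C)C(=O)C[C@@H](C(C)=C)C[C@@H]1C(C)C(=O)OC | intermediate
6 | (1R,4aR,6S,8aS)-1-(dimethoxymethyl)-4,8a-dimethyl-6-(prop-1-en-2-yl)octahydro-1H-isochromene-3,8-dione (trans-fused; CH(OMe)2 anti to Me-19; C9 epimers) | COC(OC)[C@@H]1OC(=O)C(C)[C@H]2C[C@H](C(C)=C)CC(=O)[C@]12C | intermediate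
7 | (1R,4aR,8aS)-1-(dimethoxymethyl)-4,8a-dimethyloctahydro-1H-isochromene-3,8-dione (C9 epimers) | COC(OC)[C@@H]1OC(=O)C(C)[C@H]2CCCC(=O)[C@]12C | intermediate
8 | (1R,4aR,8aS)-1-(dimethoxymethyl)-4,8a-dimethyl-3-oxo-3,4,4a,5,6,8a-hexahydro-1H-isochromen-8-yl trifluoromethanesulfonate (C9 epimers) | COC(OC)[C@@H]1OC(=O)C(C)[C@H]2CCC=C(OS(=O)(=O)C(F)(F)F)[C@]12C | intermediate
9 | (1R,4aR,8aR)-1-(dimethoxymethyl)-4,8,8a-trimethyl-1,4,4a,5,6,8a-hexahydro-3H-isochromen-3-one (C9 epimers) | COC(OC)[C@@H]1OC(=O)C(C)[C@H]2CCC=C(C)[C@]12C | intermediate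
10 | (1R,4R,4aS,8aR)-1-(dimethoxymethyl)-4-ethenyl-4,8,8a-trimethyl-1,4,4a,5,6,8a-hexahydro-3H-isochromen-3-one | COC(OC)[C@@H]1OC(=O)[C@](C)(C=C)[C@H]2CCC=C(C)[C@]12C | intermediate
11 | (3R)-3-[(1S,2R)-2-[(1R)-1-hydroxy-2,2-dimethoxyethyl]-2,3-dimethylcyclohex-3-en-1-yl]-3-methylpent-4-en-2-one | COC(OC)[C@H](O)[C@@]1(C)C(C)=CCC[C@@H]1[C@@](C)(C=C)C(C)=O | intermediate
12 | (3R)-3-[(1S,2R)-2-[(1R)-2,2-dimethoxy-1-(triethylsilyloxy)ethyl]-2,3-dimethylcyclohex-3-en-1-yl]-3-methylpent-4-en-2-one | COC(OC)[C@H](O[Si](CC)(CC)CC)[C@@]1(C)C(C)=CCC[C@@H]1[C@@](C)(C=C)C(C)=O | intermediate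
13 | N-(1-methoxyalkyl)-2,4,6-trimethylpyridinium triflate formed from the acetal carbon C7 of 12 (C7 epimers) | COC([n+]1c(C)cc(C)cc1C)[C@H](O[Si](CC)(CC)CC)[C@@]1(C)C(C)=CCC[C@@H]1[C@@](C)(C=C)C(C)=O.[O-]S(=O)(=O)C(F)(F)F | intermediate
14 | (2R)-2-[(1R,6S)-1,2-dimethyl-6-[(3R)-3-methyl-2-oxopent-4-en-3-yl]cyclohex-2-en-1-yl]-2-(triethylsilyloxy)acetaldehyde | O=C[C@H](O[Si](CC)(CC)CC)[C@@]1(C)C(C)=CCC[C@@H]1[C@@](C)(C=C)C(C)=O | intermediate
15 | (1R,2S,3R,4R,4aS,8aR)-4-ethenyl-3,4,8,8a-tetramethyl-1-(triethylsilyloxy)-1,2,3,4,4a,5,6,8a-octahydronaphthalene-2,3-diol | CC[Si](CC)(CC)O[C@H]1[C@H](O)[C@](C)(O)[C@](C)(C=C)[C@H]2CCC=C(C)[C@]12C | intermediate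
16 | (1R,2S,3R,4R,4aS,8aR)-4-ethenyl-3,4,8,8a-tetramethyl-1,2,3,4,4a,5,6,8a-octahydronaphthalene-1,2,3-triol | O[C@H]1[C@H](O)[C@](C)(O)[C@](C)(C=C)[C@H]2CCC=C(C)[C@]12C | intermediate
17 | (1R,2S,3R,4R,4aS,8aR)-4-ethenyl-3-hydroxy-3,4,8,8a-tetramethyl-1,2,3,4,4a,5,6,8a-octahydronaphthalene-1,2-diyl diacetate | CC(=O)O[C@H]1[C@H](OC(C)=O)[C@](C)(O)[C@](C)(C=C)[C@H]2CCC=C(C)[C@]12C | intermediate
18 | 4-bromofuran-2(5H)-one | BrC1=CC(=O)OC1 | starting material
19 | CNP0383656.1, (5R,6R,7S,8R,9R,10S)-6,7-diacetoxy-8-hydroxycleroda-3,11(E),13-trien-15,16-olide | CC(=O)O[C@H]1[C@H](OC(C)=O)[C@](C)(O)[C@](C)(/C=C/C2=CC(=O)OC2)[C@H]2CCC=C(C)[C@]12C | target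

Total step count: 11. Longest linear sequence: 11 steps, from (S)-carvone 1.

Steps most likely to fail

Step 9 (key pinacol cyclisation). The ketyl may be reduced further to the alcohol, or may lose the C6 silyloxy group by β-elimination, before the congested C7–C8 bond forms. Cis delivery of the two oxygens may also be incomplete. The fallback closes the same bond by a polar Nozaki–Hiyama–Kishi reaction and sets the C8 carbinol afterwards. It sets out from 11, which is silylated alone (Et3SiOTf 1.1 equiv, 2,6-lutidine, −78 °C) and stopped at 12. KN(SiMe3)2 and PhNTf2 convert the methyl ketone into the 1,1-disubstituted enol triflate F1, and the silyl triflate–collidine acetal cleavage gives the aldehyde triflate F2. CrCl2 with NiCl2 (cat.) in DMF closes ring B to the allylic alcohol F3, which carries an exocyclic C8 methylene and an equatorial C7 hydroxyl. VO(acac)2 and t-BuOOH epoxidise the allylic alkene on the face of the C7 hydroxyl to the spiro-epoxide F4. LiBHEt3 opens it at the CH2 terminus, and the route is rejoined at 15.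

Step 6 (α-vinylation). Reductive elimination at the congested quaternary centre may be slow, so that β-hydride loss from the palladium enolate or simple reprotonation takes over. The fallback is a two-stage vinylation by conjugate addition and sulfoxide elimination, setting out from 9. The lithium enolate adds to phenyl vinyl sulfoxide from the same face to give the sulfoxide F5. Thermolysis (PhMe, 110 °C, NaHCO3) causes syn-elimination and returns the route at 10.

Step 2 (aldol and lactonisation). Facial discrimination of the achiral aldehyde by the tetrasubstituted enolate may be poor, which would give the wrong configuration at C6. Retro-aldol cleavage may also compete with ring closure. The fallback replaces simple diastereoselection by reagent control, setting out from 3. The same enolate, without ZnCl2, adds to (S)-2,3-O-isopropylideneglyceraldehyde under Felkin–Anh (anti) control to give the hydroxy ester F6, which lactonises to the dioxolanyl lactone F7. H5IO6 in EtOAc cleaves the acetonide and the liberated diol to the lactone aldehyde F8. HC(OMe)3 with PPTS in MeOH returns the route at 6.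

Further compounds
F1 | step 9 | (3R)-3-[(1S,2R)-2-[(1R)-2,2-dimethoxy-1-(triethylsilyloxy)ethyl]-2,3-dimethylcyclohex-3-en-1-yl]-3-methylpenta-1,4-dien-2-yl trifluoromethanesulfonate | COC(OC)[C@H](O[Si](CC)(CC)CC)[C@@]1(C)C(C)=CCC[C@@H]1[C@@](C)(C=C)C(=C)OS(=O)(=O)C(F)(F)F
F2 | step 9 | aldehyde triflate: as 14 with the acetyl group replaced by 1-(trifluoromethanesulfonyloxy)ethenyl | O=C[C@H](O[Si](CC)(CC)CC)[C@@]1(C)C(C)=CCC[C@@H]1[C@@](C)(C=C)C(=C)OS(=O)(=O)C(F)(F)F
F3 | step 9 | allylic alcohol: as 15 with C8 carrying an exocyclic methylene in place of methyl and hydroxyl | CC[Si](CC)(CC)O[C@H]1[C@H](O)C(=C)[C@](C)(C=C)[C@H]2CCC=C(C)[C@]12C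
F4 | step 9 | spiro-epoxide of F3 at C8 (epoxide oxygen anti to Me-19, cis to the C7 hydroxyl) | CC[Si](CC)(CC)O[C@H]1[C@H](O)[C@@]2(CO2)[C@](C)(C=C)[C@H]3CCC=C(C)[C@]13C
F5 | step 6 | lactone as 10 with 2-(phenylsulfinyl)ethyl in place of vinyl on C9 (sulfur epimers) | COC(OC)[C@@H]1OC(=O)[C@](C)(CCS(=O)c3ccccc3)[C@H]2CCC=C(C)[C@]12C
F6 | step 2 | hydroxy ester as 5 with a (4S)-2,2-dimethyl-1,3-dioxolan-4-yl group in place of the dimethoxymethyl group | CC1(C)OC[C@H](O1)[C@H](O)[C@@]1(C)C(=O)C[C@@H](C(C)=C)C[C@@H]1C(C)C(=O)OC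
F7 | step 2 | keto lactone as 6 with a (4S)-2,2-dimethyl-1,3-dioxolan-4-yl group on C6 | CC1(C)OC[C@H](O1)[C@@H]1OC(=O)C(C)[C@H]2C[C@H](C(C)=C)CC(=O)[C@]12C
F8 | step 2 | keto lactone as 6 with a formyl group on C6 | O=C[C@@H]1OC(=O)C(C)[C@H]2C[C@H](C(C)=C)CC(=O)[C@]12C
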